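Larch cannot hold more D than 63.3% of its X charged, because each D, a mono adduct, takes one G, and larch has 0.95 M of G for 1.5 M of X. G is the limiting reagent there, so I count turnovers of G and set two amounts against each other: G charged and D found.

| setting | larch | cedar | elm | amber | red | ochre | green |
|---|---|---|---|---|---|---|---|
| X | 1.5 M | 1.5 M | 0.75 M | 1.5 M | 1.5 M | 1.5 M | 1.5 M |
| G | 0.95 M | 2.1 M | 1.42 M | 1.42 M | 1.42 M | 1.42 M | 1.42 M |
| temperature | 72 °C | 122 °C | 72 °C | 80 °C | 50 °C | 110 °C | 140 °C |
| remark | run made earlier | run made earlier | run made earlier |  |  |  |  |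
| time |  |  |  | 15 min | 15 min | 15 min | 15 min |

larch run (percent of the X charged)

| time / min | D / % |
|---|---|
| 1.33 | 46.4 |
| 2.00 | 47.5 |
| 3.00 | 46.6 |
| 5.00 | 46.7 |
| 10.0 | 47.1 |
| 15.0 | 46.2 |

cedar run (percent of the X charged)

| time / s | D / % |
|---|---|
| 20.0 | 76.0 |
| 40.0 | 75.1 |
| 60.0 | 74.2 |
| 80.0 | 74.2 |
| 90.0 | 73.9 |
| 120 | 74.6 |

elm run (percent of the X charged)

| time / min | D / % |
|---|---|
| 1.33 | 78.9 |
| 4.00 | 78.9 |
| 8.00 | 77.5 |
| 10.0 | 76.6 |
| 15.0 | 74.4 |

(standard deviation of a reading: 0.5 percentage points)

- a reading or a percentage of D counts all its forms, free or not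

- the flask that comes out highest in amount of D, in percent of the X charged, or "all alike" when all lie within 1.5 percentage points (amber / red / ochre / green / all alike)
- D at the end, in percent of the X charged, amber
- D at the end, in percent of the X charged, red
- D at the end, in percent of the X charged, ochre
- D at the end, in percent of the X charged, green

Larch stays level from 1.33 min onward, at a mean reading of 46.8% of X. Elm, with G above X, falls from 78.9% to 74.4%, so I read larch as the pattern for a flask short of G. My quantity is the yield on G, D found per G charged: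

[D] / [G] charged = 46.8% × 1.5 M / 0.95 M = 73.8%

The asked flasks are short of G too, so I carry this reading over:

D = 73.8% × 1.42 M / 1.5 M = 69.9% of X charged

That is my own figure for amber, red, ochre and green alike. It assumes the yield on G ignores temperature, which larch cannot show, and that red finishes at 50 °C.

The forecast reads the plateaus otherwise, “X + G ⇌ D equilibrates quickly, even at 72 °C”. It gives red 65%, amber 63%, ochre 61% and green 59.5%, and names red as highest. Where I have no slope with temperature, it has one.

The flasks come out all alike: amber 66.5%, red 66.7%, ochre 66.5%, green 67.0%. The forecast's ochre lies 5.5 percentage points below its result, and my figure 3.4 points above it. Starting from larch at its last reading, without the scatter, 46.7%, changing the temperature to ochre's leaves 46.9%, while changing G to ochre's gives 66.6%. Ochre's own yield on G is 70.2%, less than larch's reading.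

    X + G → D (k = 0.0110 M⁻¹ s⁻¹, Ea = 78.0 kJ mol⁻¹)
    X + G → Q (k = 0.00240 M⁻¹ s⁻¹, Ea = 78.0 kJ mol⁻¹)
    G + D → Z (k = 5.30 × 10⁻⁴ M⁻¹ s⁻¹, Ea = 60.0 kJ mol⁻¹)
    G + Q → Z (k = 0.0290 M⁻¹ s⁻¹, Ea = 75.0 kJ mol⁻¹)
    J ⇌ D, rate k5*(cs5 - [D]) while solid is left; crystals form when [D] > cs5 (solubility = 46.0 mM, k = 0.120 s⁻¹)
    (constants at 50 °C)

Now take the neighbour of ochre charged with 2.4 M of G. The yield on G gives 118% of X, which is more than the X charged, so the reckoning does not hold there. That flask gives 57.7%, with X at 0% and 11% of its G left.

The readings stem from a simulated flask on assumed constants; the scatter is artificial.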